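**Plan**

1. Retrosynthesis: the geranyl chain is cut first at its benzylic–vinylic bond C1''–C2'', then the C6–CH2 bond (Mannich), then the C2–aryl bond of the flavanone (conjugate addition to a chromone). The alkenyl half is cut at C3''–CH3 (carbometallation of an enyne) and at C3''–C4'' (acetylide alkylation).
2. Enabling feature: in the A-ring, C-6 carries the benzylic carbon between the C-5 and C-7 hydroxyls, so a C6–CH2–NMe2 unit can ionise to the ortho-quinone methide (C6=CH2, C7=O). The O-7 oxygen then holds an (E)-alkenylboron as a temporary tether and hands its alkenyl group to that CH2.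
3. Forward: the pyranone ring is present from the start (5,7-dihydroxychromone). MOM protection, Rh-catalysed asymmetric 1,4-arylation, deprotection and C-6 aminomethylation give one half. Homoprenyl bromide → enyne → (E)-vinyl iodide → (E)-alkenylboronic acid gives the other. The halves are joined last on the unprotected flavanone, and the amine activating group leaves in that same step.
4. Stereochemistry: C-2 (S) comes from the chiral bisphosphine in the Rh-catalysed addition. The 2''E olefin comes from syn-carboalumination and is carried with retention through I, Li, B and the final transfer.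

Key step: step 8

Assumption: the target is taken as the (2S) enantiomer with a (2''E) olefin as drawn; 5,7-dihydroxychromone, (3,4-dimethoxyphenyl)boronic acid and 5-bromo-2-methylpent-2-ene are taken as purchasable.

**Route**

Step 1
Reactants: 1 5,7-dihydroxy-4H-chromen-4-one
Product: 2 5,7-bis(methoxymethoxy)-4H-chromen-4-one
Conditions: NaH (2.5 equiv), MOMCl (2.5 equiv), DMF, 0 °C → rt
Reagents that add atoms: chloromethyl methyl ether (MOMCl), COCCl
Why: Williamson-type O-alkylation (MOM ether formation) of both phenoxides, NaH being needed because the 5-OH is hydrogen-bonded to the C-4 carbonyl; the acetals mask the acidic phenols that would otherwise quench the aryl–rhodium species of step 2.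

Step 2
Reactants: 2 5,7-bis(methoxymethoxy)-4H-chromen-4-one; 3 (3,4-dimethoxyphenyl)boronic acid
Product: 4 (2S)-2-(3,4-dimethoxyphenyl)-5,7-bis(methoxymethoxy)chroman-4-one
Conditions: [Rh(OH)(cod)]2 (2.5 mol %), (S)-MeO-F12-BIPHEP (5.5 mol %), 3 (3 equiv), toluene/H2O (10:1), 50 °C
Reagents that add atoms: none
Why: Hayashi–Miyaura rhodium-catalysed asymmetric 1,4-addition of an arylboronic acid to the chromone enone, a known enantioselective entry to flavanones in which the electron-poor atropisomeric bisphosphine speeds insertion and protonation so that ring opening to the chalcone is outrun; the C-2 stereocentre is set by the ligand, the (S)-bisphosphine being chosen because it is expected to deliver the aryl group to the enone face that gives (S)-3-arylcyclohexanones from cyclohexenone, which maps onto (2S) in the flavanone.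

Step 3
Reactants: 4 (2S)-2-(3,4-dimethoxyphenyl)-5,7-bis(methoxymethoxy)chroman-4-one
Product: 5 (2S)-5,7-dihydroxy-2-(3,4-dimethoxyphenyl)chroman-4-one
Conditions: 3 M aq. HCl/MeOH (1:5), 45 °C
Reagents that add atoms: none
Why: acid-catalysed acetal cleavage (MOM removal) frees both phenols while the aryl methyl ethers are inert, and the non-basic medium should leave C-2 untouched because ring opening of flavanones to chalcones is base-mediated.

Step 4
Reactants: 5 (2S)-5,7-dihydroxy-2-(3,4-dimethoxyphenyl)chroman-4-one
Product: 7 (2S)-6-[(dimethylamino)methyl]-5,7-dihydroxy-2-(3,4-dimethoxyphenyl)chroman-4-one, via Mannich base hydroiodide 6 (not isolated)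
Conditions: Me2N+=CH2 I− (1.0 equiv), MeCN, 0 °C → rt; aq. NaHCO3 work-up; used crude
Reagents that add atoms: N,N-dimethylmethyleneiminium iodide (Eschenmoser's salt), C=[N+](C)C.[I-]
Why: Mannich-type electrophilic aromatic aminomethylation, expected at C-6 because this carbon lies between the two free hydroxyls (O-5, O-7) and is the central, most nucleophilic carbon of their vinylogous enol system, whereas C-8 is flanked by one hydroxyl and the ring ether oxygen; the base-free medium protonates the product amine, which should suppress a second aminomethylation and spare C-2.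

Step 5
Reactants: 8 5-bromo-2-methylpent-2-ene
Product: 9 6-methylhept-5-en-1-yne
Conditions: LiC≡CH·H2NCH2CH2NH2 (1.3 equiv), DMSO, 10 °C → rt
Reagents that add atoms: lithium acetylide ethylenediamine complex, [Li+].[C-]#C.NCCN
Why: SN2 alkylation of an acetylide by a primary bromide in a dipolar aprotic solvent, a standard preparation of terminal alkynes.

Step 6
Reactants: 9 6-methylhept-5-en-1-yne
Product: 11 (1E)-1-iodo-2,6-dimethylhepta-1,5-diene, via alkenyldimethylalane 10 (not isolated)
Conditions: Me3Al (2.0 equiv), Cp2ZrCl2 (0.25 equiv), CH2Cl2, 0 °C → rt; I2, THF, −30 → 0 °C; aq. NaOH work-up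
Reagents that add atoms: trimethylaluminium, C[Al](C)C; iodine, II
Why: Negishi zirconium-catalysed carboalumination adds methyl and aluminium syn across the terminal alkyne with aluminium at C-1, which fixes the (E)-trisubstituted olefin, and iododealumination proceeds with retention; the remote trisubstituted alkene is inert.

Step 7
Reactants: 11 (1E)-1-iodo-2,6-dimethylhepta-1,5-diene
Product: 14 [(1E)-2,6-dimethylhepta-1,5-dien-1-yl]boronic acid, via alkenyllithium 12 (not isolated), via lithium alkenyltriisopropoxyborate 13 (not isolated)
Conditions: t-BuLi (2.1 equiv), Et2O, −78 °C; B(OiPr)3, −78 °C → rt; 1 M aq. HCl, 0 °C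
Reagents that add atoms: triisopropyl borate, CC(C)OB(OC(C)C)OC(C)C; water, O
Why: iodine–lithium exchange on an alkenyl iodide with retention of geometry, borylation of the alkenyllithium with a trialkyl borate and hydrolysis of the borate complex is the standard route to alkenylboronic acids.

Step 8
Reactants: 7 (2S)-6-[(dimethylamino)methyl]-5,7-dihydroxy-2-(3,4-dimethoxyphenyl)chroman-4-one; 14 [(1E)-2,6-dimethylhepta-1,5-dien-1-yl]boronic acid
Product: 17 (2S)-5,7-dihydroxy-2-(3,4-dimethoxyphenyl)-6-[(2E)-3,7-dimethylocta-2,6-dien-1-yl]chroman-4-one, via quinone methide boronate complex 15 (not isolated), via aryl borate 16 (not isolated)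
Conditions: 14 (2 equiv), 4 Å MS, 1,4-dioxane, 70 °C; aq. NH4Cl work-up
Reagents that add atoms: none
Why: Boronic acid 14 is taken up by the O-7 phenoxide of the zwitterionic Mannich base, loss of dimethylamine from C6–CH2 gives the ortho-quinone methide (C6=CH2, C7=O) still held on boron (15), and the alkenyl group then migrates from the tetracoordinate boron to the exocyclic CH2 through a six-membered cyclic transition state, which restores the aromatic A-ring (16) before work-up cleaves the O–B bond. The closest known reaction type is the Petasis-type (borono-Mannich) transfer of alkenyl groups from boron to ortho-quinone methides generated in situ from ortho-hydroxybenzyl amines, ethers or alcohols. No ring is closed and no stereocentre is created; the 2''E geometry is carried over from 14 because migration from boron proceeds with retention at the alkenyl carbon, and C-2 should not be touched because no base stronger than the borate-buffered dimethylamine is present. The selectivity needed is C–C bond formation at the benzylic carbon ahead of oligomerisation of the quinone methide through C-8 of a second molecule or its hetero-Diels–Alder capture by an olefin; it is secured by intramolecular delivery from boron bound to the hydroxyl oxygen that flanks C-6 (O-7, or equally O-5), and the site of geranylation is fixed by the position of the CH2NMe2 group.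

**Compound list**

1 | 5,7-dihydroxy-4H-chromen-4-one | O=c1ccoc2cc(O)cc(O)c12 | starting material
2 | 5,7-bis(methoxymethoxy)-4H-chromen-4-one | O=c1ccoc2cc(OCOC)cc(OCOC)c12 | intermediate
3 | (3,4-dimethoxyphenyl)boronic acid | COc1ccc(B(O)O)cc1OC | starting material
4 | (2S)-2-(3,4-dimethoxyphenyl)-5,7-bis(methoxymethoxy)chroman-4-one | COc1ccc([C@@H]2CC(=O)c3c(cc(OCOC)cc3OCOC)O2)cc1OC | intermediate
5 | (2S)-5,7-dihydroxy-2-(3,4-dimethoxyphenyl)chroman-4-one | COc1ccc([C@@H]2CC(=O)c3c(cc(O)cc3O)O2)cc1OC | intermediate
6 | (2S)-6-[(dimethylammonio)methyl]-5,7-dihydroxy-2-(3,4-dimethoxyphenyl)chroman-4-one iodide | COc1ccc([C@@H]2CC(=O)c3c(cc(O)c(C[NH+](C)C)c3O)O2)cc1OC.[I-] | intermediate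
7 | (2S)-6-[(dimethylamino)methyl]-5,7-dihydroxy-2-(3,4-dimethoxyphenyl)chroman-4-one | COc1ccc([C@@H]2CC(=O)c3c(cc(O)c(CN(C)C)c3O)O2)cc1OC | intermediate
8 | 5-bromo-2-methylpent-2-ene | CC(C)=CCCBr | starting material
9 | 6-methylhept-5-en-1-yne | C#CCCC=C(C)C | intermediate
10 | [(1E)-2,6-dimethylhepta-1,5-dien-1-yl]dimethylalane | C[Al](C)/C=C(\C)CCC=C(C)C | intermediate
11 | (1E)-1-iodo-2,6-dimethylhepta-1,5-diene | I/C=C(\C)CCC=C(C)C | intermediate
12 | [(1E)-2,6-dimethylhepta-1,5-dien-1-yl]lithium | [Li]/C=C(\C)CCC=C(C)C | intermediate
13 | lithium [(1E)-2,6-dimethylhepta-1,5-dien-1-yl]tri(propan-2-yloxy)borate | [Li+].CC(C)O[B-](OC(C)C)(OC(C)C)/C=C(\C)CCC=C(C)C | intermediate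
14 | [(1E)-2,6-dimethylhepta-1,5-dien-1-yl]boronic acid | OB(O)/C=C(\C)CCC=C(C)C | intermediate
15 | ortho-quinone methide of the flavanone (C6=CH2, C7=O) bound through O-7 to the alkenylboronic acid | COc1ccc([C@@H]2CC(=O)C3=C(O)C(=C)C(=[O+][B-](O)(O)/C=C(\C)CCC=C(C)C)C=C3O2)cc1OC | intermediate
16 | 7-O-(dihydroxyboryl) derivative of the target | COc1ccc([C@@H]2CC(=O)c3c(cc(OB(O)O)c(C/C=C(\C)CCC=C(C)C)c3O)O2)cc1OC | intermediate
17 | (2S)-5,7-dihydroxy-2-(3,4-dimethoxyphenyl)-6-[(2E)-3,7-dimethylocta-2,6-dien-1-yl]chroman-4-one | COc1ccc([C@@H]2CC(=O)c3c(cc(O)c(C/C=C(\C)CCC=C(C)C)c3O)O2)cc1OC | target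

**Summary**

Total step count: 8. Longest linear sequence: 5 steps (steps 1, 2, 3, 4 and 8; the alkenyl branch, steps 5, 6, 7 and 8, is 4 steps).

**Steps most likely to fail**

Step 8. After loss of the amine the quinone methide may leave the boron and be intercepted by C-8 of a second flavanone (methylene-bridged dimers) or by a trisubstituted olefin in a hetero-Diels–Alder reaction before the alkenyl group migrates. Prolonged heating with the liberated dimethylamine may also erode the C-2 configuration through reversible ring opening. The fallback sets out from 7 and comes back at 17, and replaces the quinone methide pathway by a palladium-catalysed cross-coupling on a fully O-acylated benzylic electrophile. Heating 7 in acetic anhydride at 100 °C (the classical exchange of a phenolic Mannich amine for acetate, with O-acetylation of both phenols) should give (2S)-6-(acetoxymethyl)-2-(3,4-dimethoxyphenyl)-4-oxochroman-5,7-diyl diacetate F1. A Suzuki–Miyaura coupling of the benzylic acetate with 14 through a π-benzylpalladium intermediate ([Pd(η3-C3H5)Cl]2, 1,5-bis(diphenylphosphino)pentane, anhydrous K3PO4, toluene, 70 °C) should give (2S)-2-(3,4-dimethoxyphenyl)-6-[(2E)-3,7-dimethylocta-2,6-dien-1-yl]-4-oxochroman-5,7-diyl diacetate F2. Near-neutral methanolysis of the two aryl acetates (NH4OAc, aq. MeOH, rt) then returns 17.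

Step 4. Attack at C-8 may compete with attack at C-6, a second aminomethylation may follow, and the free Mannich base may undergo retro-Mannich oligomerisation on concentration. The fallback sets out from 5 and comes back at 7, and replaces reliance on intrinsic ring nucleophilicity by a blocked, hydroxyl-directed aminomethylation. Silylation of the only non-chelated phenol (TIPSCl, imidazole, DMF, 0 °C) should give (2S)-5-hydroxy-2-(3,4-dimethoxyphenyl)-7-[(triisopropylsilyl)oxy]chroman-4-one F3. With O-7 capped, a hydrogen-bond-directed ortho-Mannich reaction (bis(dimethylamino)methane, toluene, 60 °C) can only be steered by the 5-OH, whose sole free ortho carbon is C-6. This should give (2S)-6-[(dimethylamino)methyl]-5-hydroxy-2-(3,4-dimethoxyphenyl)-7-[(triisopropylsilyl)oxy]chroman-4-one F4. Desilylation under mildly acidic fluoride conditions (Et3N·3HF, THF, 0 °C) returns 7.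

Step 2. Ring opening of the rhodium enolate by β-aryloxide elimination (chalcone formation), slow insertion into the doubly donor-substituted chromone, protodeboronation of the electron-rich boronic acid, or insufficient facial discrimination may each limit the step. The fallback sets out from 2 and 3 and comes back at 4, and replaces catalyst-controlled enantioselection by a resolution, at the cost of at most half of the material. A palladium(II)-catalysed conjugate addition without chiral ligand (Pd(OCOCF3)2, 2,2'-bipyridine, aq. AcOH/THF, 60 °C) should give racemic 2-(3,4-dimethoxyphenyl)-5,7-bis(methoxymethoxy)chroman-4-one F5. Kinetic resolution by Noyori asymmetric transfer hydrogenation (RuCl[(R,R)-TsDPEN](p-cymene), HCO2H/Et3N, EtOAc, rt) should reduce the (R)-enantiomer to the cis alcohol (2R,4R)-2-(3,4-dimethoxyphenyl)-5,7-bis(methoxymethoxy)chroman-4-ol F6. The unreacted (S)-ketone 4 is then separated by chromatography.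

**Further compounds**

F1 | step 8 | (2S)-6-(acetoxymethyl)-2-(3,4-dimethoxyphenyl)-4-oxochroman-5,7-diyl diacetate | COc1ccc([C@@H]2CC(=O)c3c(cc(OC(C)=O)c(COC(C)=O)c3OC(C)=O)O2)cc1OC
F2 | step 8 | (2S)-2-(3,4-dimethoxyphenyl)-6-[(2E)-3,7-dimethylocta-2,6-dien-1-yl]-4-oxochroman-5,7-diyl diacetate | COc1ccc([C@@H]2CC(=O)c3c(cc(OC(C)=O)c(C/C=C(\C)CCC=C(C)C)c3OC(C)=O)O2)cc1OC
F3 | step 4 | (2S)-5-hydroxy-2-(3,4-dimethoxyphenyl)-7-[(triisopropylsilyl)oxy]chroman-4-one | COc1ccc([C@@H]2CC(=O)c3c(cc(O[Si](C(C)C)(C(C)C)C(C)C)cc3O)O2)cc1OC
F4 | step 4 | (2S)-6-[(dimethylamino)methyl]-5-hydroxy-2-(3,4-dimethoxyphenyl)-7-[(triisopropylsilyl)oxy]chroman-4-one | COc1ccc([C@@H]2CC(=O)c3c(cc(O[Si](C(C)C)(C(C)C)C(C)C)c(CN(C)C)c3O)O2)cc1OC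
F5 | step 2 | rac-2-(3,4-dimethoxyphenyl)-5,7-bis(methoxymethoxy)chroman-4-one | COc1ccc(C2CC(=O)c3c(cc(OCOC)cc3OCOC)O2)cc1OC
F6 | step 2 | (2R,4R)-2-(3,4-dimethoxyphenyl)-5,7-bis(methoxymethoxy)chroman-4-ol | COc1ccc([C@H]2C[C@@H](O)c3c(cc(OCOC)cc3OCOC)O2)cc1OC
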